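**Overview** (germacranolide numbering: ring carbons C1–C10 with C1=C10 Z and C4=C5 E; C3 = CH–O-tigloyl; C6 = lactone O–CH; C7=C11 the butenolide alkene; C12 the lactone carbonyl; C13 the CH2OAc carbon)
- Ten-membered ring, formed second: ring-closing metathesis at C1=C10 of a butenolide that carries an allyl chain on C3 and an isopropenyl end on C9; the tiglate and the acetate are put on just before.
- Butenolide, formed first (key step): the lactone O–C6 bond is made by zerovalent-palladium ionisation of a (3S,4S)-3,4-epoxide next to an E-C5=C6 alkene, the C12 carboxylic acid capturing the C4–C5–C6 allyl unit at C6.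
- Enabling feature: the oxygens on C3 and C6 stand 1,4 across the E-C4=C5 alkene (O–C3–C4(CH3)=C5–C6–O), and C6 is cis to the C12 carboxyl on the tetrasubstituted C7=C11 alkene of the five-membered lactone; one vinyl epoxide therefore sets both stereocentres, the alkene geometry and the ring.
- Epoxy acid from an achiral (2Z,4E,6E)-trienoate by Shi epoxidation of C3=C4; trienoate by Stille coupling at C6–C7 of a dienylstannane with the Z-enol triflate of a β-keto ester.

Key step: step 11

Remark: the L-fructose-derived enantiomer of the ketone used in the Shi epoxidation is taken as available (commercial, or made from L-sorbose); it serves only as a catalyst.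

**Step 1**
Reactants: 1 (E)-3-methylpent-2-en-4-yn-1-ol
Product: 2 (2E,4E)-3-methyl-5-(tributylstannyl)penta-2,4-dien-1-ol
Conditions: Bu3SnH, PdCl2(PPh3)2 (2 mol%), THF, 0 °C
Reagents that add atoms: tributyltin hydride, CCCC[SnH](CCCC)CCCC
Why: palladium-catalysed syn-hydrostannation of the terminal alkyne should place tin on the terminal carbon (the neighbouring carbon is a branched sp2 centre) and give the E-alkenylstannane, leaving the existing E-trisubstituted alkene untouched.

**Step 2**
Reactants: 2 (2E,4E)-3-methyl-5-(tributylstannyl)penta-2,4-dien-1-ol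
Product: 3 tributyl[(1E,3E)-5-bromo-3-methylpenta-1,3-dien-1-yl]stannane
Conditions: CBr4, PPh3, 2,6-lutidine, CH2Cl2, −30 °C; used crude
Reagents that add atoms: carbon tetrabromide, BrC(Br)(Br)Br
Why: Appel bromination of the primary allylic alcohol under buffered neutral conditions should spare the acid-labile alkenylstannane and the diene geometry.

**Step 3**
Reactants: 3 tributyl[(1E,3E)-5-bromo-3-methylpenta-1,3-dien-1-yl]stannane
Product: 4 tributyl[(1E,3E)-3-methylhepta-1,3,6-trien-1-yl]stannane
Conditions: CH2=CHMgBr, Li2CuCl4 (3 mol%), THF, −78 → −20 °C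
Reagents that add atoms: vinylmagnesium bromide, C=C[Mg]Br
Why: copper-catalysed Grignard cross-coupling with an allylic bromide should occur at the unhindered primary carbon (SN2, the γ-carbon being fully substituted) with retention of the diene geometry.

**Step 4**
Reactants: 5 methyl 3-hydroxypropanoate
Product: 6 methyl 3-[(tert-butyldimethylsilyl)oxy]propanoate
Conditions: TBSCl, imidazole, DMF, rt
Reagents that add atoms: tert-butyldimethylsilyl chloride, CC(C)(C)[Si](C)(C)Cl
Why: standard silylation of a primary alcohol.

**Step 5**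
Reactants: 7 4-methylpent-4-enoic acid
Product: 8 4-methylpent-4-enoyl chloride
Conditions: (COCl)2, N,N-dimethylformamide (1 mol%), CH2Cl2, 0 °C → rt; concentrated and used crude
Reagents that add atoms: oxalyl chloride, O=C(Cl)C(=O)Cl
Why: standard acid chloride formation through the Vilsmeier-type chloroiminium species.

**Step 6**
Reactants: 6 methyl 3-[(tert-butyldimethylsilyl)oxy]propanoate (2.1 equiv); 8 4-methylpent-4-enoyl chloride
Product: 9 methyl 2-{[(tert-butyldimethylsilyl)oxy]methyl}-6-methyl-3-oxohept-6-enoate (racemic, keto–enol mixture)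
Conditions: LiN(i-Pr)2 (2.1 equiv), THF, −78 °C; then 8, −78 °C; AcOH quench at −78 °C
Reagents that add atoms: none
Why: crossed Claisen acylation of the lithium ester enolate by the acid chloride, the second equivalent of enolate serving as base for the more acidic product; at −78 °C the β-silyloxy enolate should not eliminate silanolate.

**Step 7**
Reactants: 9 methyl 2-{[(tert-butyldimethylsilyl)oxy]methyl}-6-methyl-3-oxohept-6-enoate
Product: 10 methyl (2Z)-2-{[(tert-butyldimethylsilyl)oxy]methyl}-6-methyl-3-{[(trifluoromethyl)sulfonyl]oxy}hepta-2,6-dienoate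
Conditions: LiN(SiMe3)2, Et2O, −78 °C; then Tf2O, −78 → −20 °C
Reagents that add atoms: trifluoromethanesulfonic anhydride, O=S(=O)(OS(=O)(=O)C(F)(F)F)C(F)(F)F
Why: O-sulfonylation of the lithium enolate of the β-keto ester, in which lithium bridges the enolate and ester oxygens, should give the enol triflate with the triflate cis to the ester (Z).

**Step 8**
Reactants: 4 tributyl[(1E,3E)-3-methylhepta-1,3,6-trien-1-yl]stannane; 10 methyl (2Z)-enol triflate
Product: 11 methyl (2Z,4E,6E)-2-{[(tert-butyldimethylsilyl)oxy]methyl}-6-methyl-3-(3-methylbut-3-en-1-yl)deca-2,4,6,9-tetraenoate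
Conditions: Pd2(dba)3 (2.5 mol%), AsPh3 (20 mol%), LiCl (3 equiv), N-methylpyrrolidone, 40 °C
Reagents that add atoms: none
Why: Stille coupling of an alkenyl triflate with an alkenylstannane proceeds with retention at both sp2 carbons, which places C6 cis to the ester on the tetrasubstituted alkene and keeps both E alkenes of the diene.

**Step 9**
Reactants: 11 methyl (2Z,4E,6E)-tetraenoate
Product: 12 methyl (2Z,4E)-2-{[(tert-butyldimethylsilyl)oxy]methyl}-3-(3-methylbut-3-en-1-yl)-5-[(2S,3S)-2-methyl-3-(prop-2-en-1-yl)oxiran-2-yl]penta-2,4-dienoate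
Conditions: Oxone (2KHSO5·KHSO4·K2SO4), 1,2:4,5-di-O-isopropylidene-β-L-erythro-2,3-hexodiulo-2,6-pyranose (30 mol%), K2CO3, Bu4NHSO4, MeCN/dimethoxymethane/aq. Na2B4O7–Na2EDTA buffer (pH 10.5), −5 °C
Reagents that add atoms: potassium peroxymonosulfate (active component of Oxone), [K+].[O-]S(=O)(=O)OO
Why: Shi asymmetric epoxidation, in which the chiral dioxirane should react fastest with the only trisubstituted alkene (the distal C3=C4 of the trienoate; the other conjugated alkenes are deactivated by the ester and the two terminal alkenes fit its spiro transition state poorly) and, with the L-fructose-derived ketone, should deliver oxygen to the face that gives the (3S,4S)-epoxide, which creates both stereocentres of the route.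

**Step 10**
Reactants: 12 methyl epoxy dienoate
Product: 13 (2Z,4E)-2-{[(tert-butyldimethylsilyl)oxy]methyl}-3-(3-methylbut-3-en-1-yl)-5-[(2S,3S)-2-methyl-3-(prop-2-en-1-yl)oxiran-2-yl]penta-2,4-dienoic acid
Conditions: LiOH·H2O, THF/MeOH/H2O (3:1:1), rt; then AcOH to pH 5 at 0 °C, extraction; used at once
Reagents that add atoms: lithium hydroxide, [Li+].[OH-]
Why: saponification of the methyl ester under conditions to which the epoxide and the silyl ether are inert; the stereocentres are not touched.

**Step 11**
Reactants: 13 epoxy dienoic acid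
Product: 14 (5R)-3-{[(tert-butyldimethylsilyl)oxy]methyl}-5-[(1E,3S)-3-hydroxy-2-methylhexa-1,5-dien-1-yl]-4-(3-methylbut-3-en-1-yl)furan-2(5H)-one
Conditions: Pd(PPh3)4 (5 mol%), THF (0.02 M), 0 °C → rt
Reagents that add atoms: none
Why: Zerovalent palladium should add to the C5=C6 alkene anti to the allylic C4–O bond of the epoxide and ionise it to an η3-allyl complex spanning C4–C5–C6, whose C3 alkoxide is protonated by the carboxylic acid; the C12 carboxylate then attacks C6 from the face opposite to palladium and releases the catalyst. The closest known reaction type is the Tsuji–Trost 1,4-addition of carboxylic acids to vinyl epoxides, together with palladium-catalysed allylic lactonisation. The butenolide closes in the 5-exo mode (O–C12–C11=C7–C6, the rest of the allyl unit staying outside the new ring); attack at C4 is excluded because it would need a seven-membered ring at a quaternary centre. The new stereocentre C6 is controlled by the epoxide carbon C4 through two inversions (net syn 1,3-transposition), so the (3S,4S)-epoxide with the E-C5=C6 alkene should give 6R while C3 keeps its configuration. The step needs the E geometry at C4=C5, which is secured because the larger C3 substituent rather than the methyl group takes the syn position at the allyl terminus in the ionising conformer. It also needs ring closure to outrun isomerisation of the allyl complex, which the carboxylate held cis to C6 on the C7=C11 alkene should provide.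

**Step 12**
Reactants: 14 hydroxy butenolide
Product: 15 (1E,3S)-1-[(2R)-4-{[(tert-butyldimethylsilyl)oxy]methyl}-3-(3-methylbut-3-en-1-yl)-5-oxo-2,5-dihydrofuran-2-yl]-2-methylhexa-1,5-dien-3-yl (2E)-2-methylbut-2-enoate
Conditions: tigloyl chloride, pyridine, 4-(dimethylamino)pyridine (10 mol%), CH2Cl2, 0 °C
Reagents that add atoms: tigloyl chloride, C/C=C(\C)C(Cl)=O
Why: acylation of the only free hydroxyl group under weakly basic conditions that should not epimerise C6; the tiglate is the stable E isomer and no stereocentre is touched.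

**Step 13**
Reactants: 15 tiglate silyl ether
Product: 16 (1E,3S)-1-[(2R)-4-(hydroxymethyl)-3-(3-methylbut-3-en-1-yl)-5-oxo-2,5-dihydrofuran-2-yl]-2-methylhexa-1,5-dien-3-yl (2E)-2-methylbut-2-enoate
Conditions: HF·pyridine, pyridine, THF, 0 °C
Reagents that add atoms: none
Why: buffered fluoride cleavage of the primary silyl ether, carried out before the acid-sensitive cyclodecadiene exists.

**Step 14**
Reactants: 16 primary alcohol
Product: 17 (1E,3S)-1-[(2R)-4-(acetoxymethyl)-3-(3-methylbut-3-en-1-yl)-5-oxo-2,5-dihydrofuran-2-yl]-2-methylhexa-1,5-dien-3-yl (2E)-2-methylbut-2-enoate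
Conditions: Ac2O, pyridine, 4-(dimethylamino)pyridine (5 mol%), CH2Cl2, 0 °C
Reagents that add atoms: acetic anhydride, CC(=O)OC(C)=O
Why: standard acetylation of the primary alcohol.

**Step 15**
Reactants: 17 acyclic diene diester
Product: 18 (3S,6R)-13-acetoxy-3-[(E)-2-methylbut-2-enoyloxy]germacra-1(10)Z,4E,7(11)-trien-12,6-olide (target)
Conditions: second-generation Grubbs catalyst RuCl2(=CHPh)(PCy3)(H2IMes) (10 mol%, in portions), 1,4-benzoquinone (20 mol%), toluene (0.5 mM), 60 °C
Reagents that add atoms: none
Why: ring-closing metathesis, in which the ruthenium carbene should form at the monosubstituted C1 vinyl group and close onto the 1,1-disubstituted C10 alkene with loss of ethylene, the tri- and tetrasubstituted and acyl-conjugated alkenes being inert; the cis (Z) trisubstituted alkene is the geometry expected for closure of a ten-membered ring that already holds the E-C4=C5 alkene, and no stereocentre is touched.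

**Compound list**
1 | (E)-3-methylpent-2-en-4-yn-1-ol | C#C/C(C)=C/CO | starting material
2 | (2E,4E)-3-methyl-5-(tributylstannyl)penta-2,4-dien-1-ol | OC/C=C(C)/C=C/[Sn](CCCC)(CCCC)CCCC | intermediate
3 | tributyl[(1E,3E)-5-bromo-3-methylpenta-1,3-dien-1-yl]stannane | BrC/C=C(C)/C=C/[Sn](CCCC)(CCCC)CCCC | intermediate
4 | tributyl[(1E,3E)-3-methylhepta-1,3,6-trien-1-yl]stannane | C=CC/C=C(C)/C=C/[Sn](CCCC)(CCCC)CCCC | intermediate
5 | methyl 3-hydroxypropanoate | COC(=O)CCO | starting material
6 | methyl 3-[(tert-butyldimethylsilyl)oxy]propanoate | COC(=O)CCO[Si](C)(C)C(C)(C)C | intermediate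
7 | 4-methylpent-4-enoic acid | C=C(C)CCC(=O)O | starting material
8 | 4-methylpent-4-enoyl chloride | C=C(C)CCC(Cl)=O | intermediate
9 | methyl 2-{[(tert-butyldimethylsilyl)oxy]methyl}-6-methyl-3-oxohept-6-enoate (racemic) | COC(=O)C(CO[Si](C)(C)C(C)(C)C)C(=O)CCC(C)=C | intermediate
10 | methyl (2Z)-2-{[(tert-butyldimethylsilyl)oxy]methyl}-6-methyl-3-{[(trifluoromethyl)sulfonyl]oxy}hepta-2,6-dienoate | COC(=O)/C(CO[Si](C)(C)C(C)(C)C)=C(\OS(=O)(=O)C(F)(F)F)CCC(C)=C | intermediate
11 | methyl (2Z,4E,6E)-2-{[(tert-butyldimethylsilyl)oxy]methyl}-6-methyl-3-(3-methylbut-3-en-1-yl)deca-2,4,6,9-tetraenoate | COC(=O)/C(CO[Si](C)(C)C(C)(C)C)=C(CCC(C)=C)\C=C\C(C)=C\CC=C | intermediate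
12 | methyl (2Z,4E)-2-{[(tert-butyldimethylsilyl)oxy]methyl}-3-(3-methylbut-3-en-1-yl)-5-[(2S,3S)-2-methyl-3-(prop-2-en-1-yl)oxiran-2-yl]penta-2,4-dienoate | COC(=O)/C(CO[Si](C)(C)C(C)(C)C)=C(CCC(C)=C)\C=C\[C@]1(C)O[C@H]1CC=C | intermediate
13 | (2Z,4E)-2-{[(tert-butyldimethylsilyl)oxy]methyl}-3-(3-methylbut-3-en-1-yl)-5-[(2S,3S)-2-methyl-3-(prop-2-en-1-yl)oxiran-2-yl]penta-2,4-dienoic acid | OC(=O)/C(CO[Si](C)(C)C(C)(C)C)=C(CCC(C)=C)\C=C\[C@]1(C)O[C@H]1CC=C | intermediate
14 | (5R)-3-{[(tert-butyldimethylsilyl)oxy]methyl}-5-[(1E,3S)-3-hydroxy-2-methylhexa-1,5-dien-1-yl]-4-(3-methylbut-3-en-1-yl)furan-2(5H)-one | C=CC[C@H](O)/C(C)=C/[C@H]1OC(=O)C(CO[Si](C)(C)C(C)(C)C)=C1CCC(C)=C | intermediate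
15 | (1E,3S)-1-[(2R)-4-{[(tert-butyldimethylsilyl)oxy]methyl}-3-(3-methylbut-3-en-1-yl)-5-oxo-2,5-dihydrofuran-2-yl]-2-methylhexa-1,5-dien-3-yl (2E)-2-methylbut-2-enoate | C=CC[C@H](OC(=O)/C(C)=C/C)/C(C)=C/[C@H]1OC(=O)C(CO[Si](C)(C)C(C)(C)C)=C1CCC(C)=C | intermediate
16 | (1E,3S)-1-[(2R)-4-(hydroxymethyl)-3-(3-methylbut-3-en-1-yl)-5-oxo-2,5-dihydrofuran-2-yl]-2-methylhexa-1,5-dien-3-yl (2E)-2-methylbut-2-enoate | C=CC[C@H](OC(=O)/C(C)=C/C)/C(C)=C/[C@H]1OC(=O)C(CO)=C1CCC(C)=C | intermediate
17 | (1E,3S)-1-[(2R)-4-(acetoxymethyl)-3-(3-methylbut-3-en-1-yl)-5-oxo-2,5-dihydrofuran-2-yl]-2-methylhexa-1,5-dien-3-yl (2E)-2-methylbut-2-enoate | C=CC[C@H](OC(=O)/C(C)=C/C)/C(C)=C/[C@H]1OC(=O)C(COC(C)=O)=C1CCC(C)=C | intermediate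
18 | (3S,6R)-13-acetoxy-3-[(E)-2-methylbut-2-enoyloxy]germacra-1(10)Z,4E,7(11)-trien-12,6-olide | C/C=C(\C)C(=O)O[C@H]1C/C=C(/C)CCC2=C(COC(C)=O)C(=O)O[C@@H]2/C=C/1C | target

**Step count and risks**
Total step count: 15. Longest linear sequence: 11 steps (for example 5 → 6 → 9 → 10 → 11 → 12 → 13 → 14 → 15 → 16 → 17 → 18).

Steps most likely to fail:

1. Step 15 (ring-closing metathesis). The strained ten-membered ring may not close on the rigid butenolide substrate: the vinyl group may instead enter intermolecular metathesis (oligomerisation), the catalyst may stall at the hindered 1,1-disubstituted alkene, or the ring may close with the wrong alkene geometry.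

2. Step 9 (Shi epoxidation). Site discrimination may be insufficient: the isolated 1,1-disubstituted alkene may be epoxidised in competition with C3=C4, or over-oxidation may set in before conversion is complete. Fallback: the epoxide is introduced before fragment coupling, on a substrate that holds no 1,1-disubstituted alkene. Setting out from 4, the same Shi conditions would epoxidise the trisubstituted alkene of the stannyl diene to give tributyl{(E)-2-[(2S,3S)-2-methyl-3-(prop-2-en-1-yl)oxiran-2-yl]ethenyl}stannane F1. Stille coupling of F1 with 10 under phosphine-free conditions (PdCl2(MeCN)2, LiCl, DMF, rt), where oxidative addition to the triflate should outpace ionisation of the vinyl epoxide, comes back to the route at 12.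

3. Step 11 (key step). The 1,3-chirality transfer may be eroded if the free acid opens its own vinyl epoxide without palladium during handling, or if syn/anti isomerisation at the tertiary allyl terminus competes with ring closure and leaks to the Z-alkene with the opposite C6 configuration. Fallback: the carboxylic acid is never set free next to the epoxide, and the lactone is closed by acyl substitution instead. Setting out from 12, the known palladium-catalysed 1,4-addition of acetic acid to a vinyl epoxide (Pd(PPh3)4, AcOH, THF, 0 °C) would give methyl (2Z,4R,5E,7S)-4-acetoxy-2-{[(tert-butyldimethylsilyl)oxy]methyl}-7-hydroxy-6-methyl-3-(3-methylbut-3-en-1-yl)deca-2,5,9-trienoate F2. K2CO3 in MeOH at 0 °C would cleave the acetate, and the C6 alkoxide would close onto the cis methyl ester, which comes back to the route at 14.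

**Further compounds**
F1 | step 9 | tributyl{(E)-2-[(2S,3S)-2-methyl-3-(prop-2-en-1-yl)oxiran-2-yl]ethenyl}stannane | C=CC[C@@H]1O[C@@]1(C)/C=C/[Sn](CCCC)(CCCC)CCCC
F2 | step 11 | methyl (2Z,4R,5E,7S)-4-acetoxy-2-{[(tert-butyldimethylsilyl)oxy]methyl}-7-hydroxy-6-methyl-3-(3-methylbut-3-en-1-yl)deca-2,5,9-trienoate | COC(=O)/C(CO[Si](C)(C)C(C)(C)C)=C(CCC(C)=C)\[C@H](OC(C)=O)/C=C(C)/[C@@H](O)CC=C
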